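**Retrosynthetic overview**

1. Target 24 ⇒ tricyclic 3-ketone 18: the C3 methyl and the C1 carbonyl come from MeLi addition and an oxidative 1,3-transposition; the esters (O9 first, then O8) and the free 7-OH come from an ordered acylation/desilylation end game.
2. 18 ⇒ cis-fused six/seven bicycle 16: the cyclobutane C4–C5–C11–C10 is closed last, through C4–C10, by 4-exo attack of the C4 α′-enolate on a C9–C10 epoxide. Enabling feature: C4 (next to C3, a ketone at this stage) and the fully substituted C10 are 1,4-related through the cis C5–C11 fusion bond shared by the six- and seven-membered rings, and the C9 oxygen of the target lies anti to C4 across C9–C10, the imprint of an anti epoxide opening.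
3. 16 ⇒ 11: seven-membered ring by ring-closing metathesis (C9=C10), then 8-OH-directed epoxidation; C7/C8 by a (Z)-γ-alkoxyallylboration of the neopentyl aldehyde 8.
4. 8 ⇒ 4 ⇒ 2 + 3: the cis C5/C11 arms arise by glycol cleavage of the five-membered ring of a cis-hydrindanone made by a catalytic enantioselective Diels–Alder reaction.
5. Ring order: six-membered ring (step 2), seven-membered ring (step 9), four-membered ring (step 14); the five-membered ring of 4 is temporary and is cleaved in step 5.

Key step: step 14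

Remark (locants): C1–C11 are the longipinane locants of the target (C1 ring carbonyl, C2=C3 alkene, cyclobutane C4–C5–C11–C10, C6 gem-dimethyl carbon, C7–C9 oxygenated carbons); they are used for the bicyclic and tricyclic intermediates as well.
Remark (assumption): the (R)-oxazaborolidinium catalyst of step 2 is taken to give the (3aS,7aR) adduct; if the facial sense is the opposite, the (S)-catalyst is used and nothing else changes.
Remark (assumption): 3-(methoxymethoxy)prop-1-ene, (+)-Ipc2BOMe, angelic acid and (R)-2-methylbutanoic acid are taken as catalogue reagents.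

**Route**

Step 1
Reactants: 1 but-3-en-2-one
Product: 2 2-(triisopropylsilyloxy)buta-1,3-diene
Conditions: TIPSOTf, Et3N, Et2O, 0 °C to rt
Reagents that add atoms: triisopropylsilyl trifluoromethanesulfonate, CC(C)[Si](C(C)C)(C(C)C)OS(=O)(=O)C(F)(F)F
Why: Soft enolisation and O-silylation of the methyl ketone (silyl enol ether formation) should give the 2-silyloxydiene; no stereocentre is formed.

Step 2
Reactants: 2 2-(triisopropylsilyloxy)buta-1,3-diene; 3 4,4-dimethylcyclopent-2-en-1-one
Product: 4 (3aS,7aR)-3,3-dimethyl-5-(triisopropylsilyloxy)-2,3,3a,4,7,7a-hexahydro-1H-inden-1-one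
Conditions: (R)-1-(2-methylphenyl)-3,3-diphenyltetrahydro-1H,3H-pyrrolo[1,2-c][1,3,2]oxazaborole (20 mol %), Tf2NH (20 mol %), CH2Cl2, −78 to −20 °C
Reagents that add atoms: none
Why: Catalytic enantioselective Diels–Alder reaction (cationic oxazaborolidine activation of the enone): the siloxy carbon ends para to the acyl-bearing carbon, the ring alkene of 3 enforces the cis C5/C11 fusion, and the catalyst shields one enone face so that both centres are set together.

Step 3
Reactants: 4 cis-hydrindanone silyl enol ether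
Product: 6 (2R,3aS,7aR)-2-hydroxy-3,3-dimethyl-5-(triisopropylsilyloxy)-2,3,3a,4,7,7a-hexahydro-1H-inden-1-one, via potassium enolate 5 (not isolated)
Conditions: KN(SiMe3)2, THF, −78 °C; then 2-(phenylsulfonyl)-3-phenyloxaziridine, −78 °C; H2O
Reagents that add atoms: 2-(phenylsulfonyl)-3-phenyloxaziridine, O=S(=O)(c1ccccc1)N1OC1c1ccccc1
Why: Kinetic deprotonation at the CH2 next to the ketone (not at the ring-fusion CH) and Davis oxaziridine hydroxylation of the enolate from the convex face should give the α-ketol; this carbinol centre is destroyed in step 5, so either epimer serves.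

Step 4
Reactants: 6 α-ketol
Product: 7 (1R,2R,3aS,7aR)-1,3,3-trimethyl-5-(triisopropylsilyloxy)-2,3,3a,4,7,7a-hexahydro-1H-indene-1,2-diol
Conditions: MeLi (2.5 equiv), THF, −78 to 0 °C; H2O
Reagents that add atoms: methyllithium, [Li]C
Why: 1,2-Addition of methyllithium to the ketone from the convex face of the cis-hydrindane should give the tertiary alcohol; both carbinol centres are destroyed in step 5.

Step 5
Reactants: 7 diol
Product: 8 2-[(1S,6R)-6-acetyl-3-(triisopropylsilyloxy)cyclohex-3-en-1-yl]-2-methylpropanal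
Conditions: NaIO4, wet silica gel, CH2Cl2, rt
Reagents that add atoms: none
Why: Periodate glycol cleavage (Malaprade reaction) opens the five-membered ring to the methyl ketone and the neopentyl aldehyde, leaving the two arms cis as set in step 2; the neutral conditions should spare the silyl enol ether and the epimerisable C11.

Step 6
Reactants: 8 keto aldehyde
Product: 9 1-[(1R,6S)-6-[(3S,4S)-3-hydroxy-4-(methoxymethoxy)-2-methylhex-5-en-2-yl]-4-(triisopropylsilyloxy)cyclohex-3-en-1-yl]ethan-1-one
Conditions: 3-(methoxymethoxy)prop-1-ene, s-BuLi, THF, −78 °C; (+)-Ipc2BOMe; BF3·OEt2; then 8, −78 °C; ethanolamine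
Reagents that add atoms: 3-(methoxymethoxy)prop-1-ene, C=CCOCOC
Why: Brown (Z)-γ-alkoxyallylboration: the chair transition state of the (Z)-borane gives the syn 7-hydroxy-8-alkoxy pair and the isopinocampheyl groups direct attack to the Re face of the aldehyde, setting C7 and C8, while the hindered methyl ketone should not react at −78 °C.

Step 7
Reactants: 9 hydroxy MOM ether
Product: 10 1-[(1R,6S)-6-[(3S,4S)-3-(tert-butyldimethylsilyloxy)-4-(methoxymethoxy)-2-methylhex-5-en-2-yl]-4-(triisopropylsilyloxy)cyclohex-3-en-1-yl]ethan-1-one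
Conditions: TBSOTf, 2,6-lutidine, CH2Cl2, −78 to 0 °C
Reagents that add atoms: tert-butyldimethylsilyl trifluoromethanesulfonate, CC(C)(C)[Si](C)(C)OS(=O)(=O)C(F)(F)F
Why: Silyl ether formation at the hindered C7 hydroxyl with the reactive triflate; no stereocentre is touched.

Step 8
Reactants: 10 methyl ketone
Product: 11 tert-butyl{[(3S,4S)-4-(methoxymethoxy)-2-methyl-2-[(1S,6R)-6-(prop-1-en-2-yl)-3-(triisopropylsilyloxy)cyclohex-3-en-1-yl]hex-5-en-3-yl]oxy}dimethylsilane
Conditions: Cp2TiMe2, toluene, 65 °C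
Reagents that add atoms: dimethyltitanocene, [CH3-].[CH3-].[Ti+4].c1cc[cH-]c1.c1cc[cH-]c1
Why: Petasis methylenation converts the methyl ketone into the isopropenyl group without base, so the C11 centre α to the ketone should stay cis to the C5 arm.

Step 9
Reactants: 11 triene
Product: 12 (5S,7S,8S,11R)-7-(tert-butyldimethylsilyloxy)-8-(methoxymethoxy)-6,6,10-trimethyl-3-(triisopropylsilyloxy)-cis-bicyclo[5.4.0]undeca-2,9-diene (longipinane locants)
Conditions: second-generation Grubbs catalyst RuCl2(=CHPh)(PCy3)(H2IMes) (5 mol %), toluene, 80 °C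
Reagents that add atoms: none
Why: Ring-closing metathesis of the isopropenyl and vinyl groups closes the seven-membered ring with the trisubstituted C9=C10 alkene, helped by the cis arms and the gem-dimethyl group; no stereocentre changes.

Step 10
Reactants: 12 bicyclic silyl enol ether
Product: 13 (5S,7S,8S,11R)-7-(tert-butyldimethylsilyloxy)-8-(methoxymethoxy)-6,6,10-trimethyl-cis-bicyclo[5.4.0]undeca-1,9-dien-3-one (longipinane locants)
Conditions: Pd(OAc)2 (1.2 equiv), MeCN, rt to 40 °C
Reagents that add atoms: none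
Why: Saegusa–Ito oxidation: palladation of the silyl enol ether at C2 and β-hydride loss from C1 should give the C3 ketone with the C1=C2 alkene, which leaves C4 as the only α-CH2.

Step 11
Reactants: 13 enone MOM ether
Product: 14 (5S,7S,8S,11R)-7-(tert-butyldimethylsilyloxy)-8-hydroxy-6,6,10-trimethyl-cis-bicyclo[5.4.0]undeca-1,9-dien-3-one (longipinane locants)
Conditions: Me2BBr, CH2Cl2, −78 °C; then aq. NaHCO3
Reagents that add atoms: none
Why: Acetal cleavage with bromodimethylborane removes the methoxymethyl group selectively at low temperature and should leave the TBS ether, the enone and the trisubstituted alkene intact.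

Step 12
Reactants: 14 allylic alcohol
Product: 15 (5S,7S,8S,9R,10S,11R)-7-(tert-butyldimethylsilyloxy)-9,10-epoxy-8-hydroxy-6,6,10-trimethyl-cis-bicyclo[5.4.0]undec-1-en-3-one (longipinane locants)
Conditions: VO(acac)2 (5 mol %), t-BuOOH, CH2Cl2, 0 °C to rt
Reagents that add atoms: tert-butyl hydroperoxide, CC(C)(C)OO
Why: Hydroxyl-directed vanadium-catalysed epoxidation delivers oxygen to C9=C10 on the face of the allylic 8-hydroxyl (syn epoxy alcohol), which is also the face opposite the six-membered ring, and so sets C9 and C10; the enone alkene is not attacked.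

Step 13
Reactants: 15 epoxy alcohol
Product: 16 (5S,7S,8S,9R,10S,11R)-7-(tert-butyldimethylsilyloxy)-9,10-epoxy-6,6,10-trimethyl-8-(triethylsilyloxy)-cis-bicyclo[5.4.0]undec-1-en-3-one (longipinane locants)
Conditions: TESCl, imidazole, DMAP (cat.), DMF, 0 °C to rt
Reagents that add atoms: chlorotriethylsilane, CC[Si](Cl)(CC)CC
Why: Silyl ether formation under mild basic conditions protects O8 with a group more labile than the TBS ether at O7; no stereocentre is touched.

Step 14
Reactants: 16 epoxy enone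
Product: 18 (4S,5R,7S,8S,9S,10S,11R) tricyclic hydroxy enone (C3 ketone, C1=C2 alkene, cyclobutane C4–C5–C11–C10, 9-OH, 8-OTES, 7-OTBS), via lithium enolate 17 (not isolated)
Conditions: LiN(i-Pr)2 (1.1 equiv), THF, −78 °C; then Sc(OTf)3 (0.2 equiv), −78 to 0 °C; H2O
Reagents that add atoms: none
Why: Proposed new method: Kinetic deprotonation of the enone at C4 (α′, the only CH2 next to the carbonyl) gives the cross-conjugated lithium enolate 17, whose C4 opens the epoxide at the fully substituted C10 in a Lewis-acid-assisted SN2 step; the closest known reaction types are the Stork epoxynitrile cyclisation (4-exo preferred over 5-endo) and the metal-salt-promoted alkylation of lithium ketone enolates by epoxides, neither shown for a ketone enolate attacking a fully substituted oxirane carbon inside a bicycle. The four-membered ring closes in the 4-exo-tet mode, because C4 and C10 are 1,4-related through the cis C5–C11 bond and lie gauche on the same face of the bicycle. C10 is set by inversion (C4 enters anti to the departing oxygen), C4 by the constraint that the new bond can form only on the face carrying the C11–C10 bond, and C9 keeps the epoxide oxygen, which therefore ends anti to C4 as in the target. The step needs α′ rather than γ deprotonation (a C11 anion would expel the epoxide by vinylogous β-elimination), secured by the hindered amide base at −78 °C without excess ketone. It also needs attack at C10 rather than C9, secured because the 5-endo path cannot reach the C9–O axis and scandium activation favours cleavage at the more substituted carbon. O-Alkylation cannot compete, since it would place an alkene at a bridgehead of a bicyclo[2.2.2] framework.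

Step 15
Reactants: 18 tricyclic hydroxy enone
Product: 19 (3S,4S,5R,7S,8S,9S,10S,11R) tricyclic diol (3-methyl-3-hydroxy, C1=C2 alkene, 9-OH, 8-OTES, 7-OTBS)
Conditions: MeLi (2.5 equiv), THF, −78 °C; H2O
Reagents that add atoms: methyllithium, [Li]C
Why: 1,2-Addition of methyllithium to the enone carbonyl from the side of the C5 bridge (away from the C10 methyl) should give the tertiary allylic alcohol; this centre is removed again in step 17.

Step 16
Reactants: 19 tricyclic diol
Product: 20 (3S,4S,5R,7S,8S,9S,10S,11R) 9-O-[(R)-2-methylbutanoyl] ester of 19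
Conditions: (R)-2-methylbutanoic acid, DCC, DMAP (cat.), CH2Cl2, 0 °C to rt
Reagents that add atoms: (R)-2-methylbutanoic acid, CC[C@@H](C)C(=O)O
Why: Steglich esterification acylates the only secondary hydroxyl (C9), the tertiary allylic alcohol being inert; C9 is retained and the mild conditions should keep the α-centre of the acid.

Step 17
Reactants: 20 tertiary allylic alcohol ester
Product: 21 (4R,5S,7S,8S,9S,10R,11R)-7-(tert-butyldimethylsilyloxy)-9-[(R)-2-methylbutanoyloxy]-8-(triethylsilyloxy)longipin-2-en-1-one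
Conditions: pyridinium chlorochromate (C5H5NH)[CrO3Cl], NaOAc, 4 Å MS, CH2Cl2, rt
Reagents that add atoms: pyridinium chlorochromate, [O-][Cr](=O)(=O)Cl.c1cc[nH+]cc1
Why: Dauben–Babler oxidative 1,3-transposition: the chromate ester of the tertiary allylic alcohol shifts to C1 by a [3,3] rearrangement (delivering a chromium-bound oxygen to C1) and is oxidised to the C1 ketone, giving the 3-methyl enone of the target.

Step 18
Reactants: 21 bis-silyl ether
Product: 22 (4R,5S,7S,8S,9S,10R,11R)-7-(tert-butyldimethylsilyloxy)-8-hydroxy-9-[(R)-2-methylbutanoyloxy]longipin-2-en-1-one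
Conditions: HF·pyridine, pyridine, THF, 0 °C
Reagents that add atoms: none
Why: Selective fluoride desilylation: the triethylsilyl ether should be cleaved much faster than the hindered TBS ether at O7, and the buffered medium should suppress acyl migration from O9.

Step 19
Reactants: 22 8-alcohol
Product: 23 (4R,5S,7S,8S,9S,10R,11R)-8-angeloyloxy-7-(tert-butyldimethylsilyloxy)-9-[(R)-2-methylbutanoyloxy]longipin-2-en-1-one
Conditions: angelic acid, 2,4,6-trichlorobenzoyl chloride, Et3N, toluene, rt; then 22, 80 °C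
Reagents that add atoms: angelic acid, C/C=C(/C)C(=O)O
Why: Yamaguchi-type esterification through the mixed anhydride, run without a nucleophilic catalyst, should acylate O8 without isomerising the (Z)-alkene of the angelate to the tiglate.

Step 20
Reactants: 23 TBS ether
Product: 24 (4R,5S,7S,8R,9S,10R,11R)-8-angeloyloxy-7-hydroxy-9-[(R)-2-methylbutanoyloxy]longipin-2-en-1-one (target)
Conditions: HF (48 % aq.), MeCN, 0 °C to rt
Reagents that add atoms: none
Why: Acidic fluoride desilylation removes the TBS group under conditions that should leave both esters and the enone untouched and not promote acyl migration to O7.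

**Compound list**

1 | but-3-en-2-one | CC(=O)C=C | starting material
2 | 2-(triisopropylsilyloxy)buta-1,3-diene | C=CC(=C)O[Si](C(C)C)(C(C)C)C(C)C | intermediate
3 | 4,4-dimethylcyclopent-2-en-1-one | CC1(C)CC(=O)C=C1 | starting material
4 | (3aS,7aR)-3,3-dimethyl-5-(triisopropylsilyloxy)-2,3,3a,4,7,7a-hexahydro-1H-inden-1-one | O=C1CC(C)(C)[C@H]2CC(O[Si](C(C)C)(C(C)C)C(C)C)=CC[C@@H]12 | intermediate
5 | potassium (3aS,7aR)-3,3-dimethyl-5-(triisopropylsilyloxy)-3a,4,7,7a-tetrahydro-3H-inden-1-olate | [K+].[O-]C1=CC(C)(C)[C@H]2CC(O[Si](C(C)C)(C(C)C)C(C)C)=CC[C@@H]12 | intermediate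
6 | (2R,3aS,7aR)-2-hydroxy-3,3-dimethyl-5-(triisopropylsilyloxy)-2,3,3a,4,7,7a-hexahydro-1H-inden-1-one | O=C1[C@H](O)C(C)(C)[C@H]2CC(O[Si](C(C)C)(C(C)C)C(C)C)=CC[C@@H]12 | intermediate
7 | (1R,2R,3aS,7aR)-1,3,3-trimethyl-5-(triisopropylsilyloxy)-2,3,3a,4,7,7a-hexahydro-1H-indene-1,2-diol | C[C@]1(O)[C@H](O)C(C)(C)[C@H]2CC(O[Si](C(C)C)(C(C)C)C(C)C)=CC[C@@H]12 | intermediate
8 | 2-[(1S,6R)-6-acetyl-3-(triisopropylsilyloxy)cyclohex-3-en-1-yl]-2-methylpropanal | CC(=O)[C@@H]1CC=C(O[Si](C(C)C)(C(C)C)C(C)C)C[C@@H]1C(C)(C)C=O | intermediate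
9 | 1-[(1R,6S)-6-[(3S,4S)-3-hydroxy-4-(methoxymethoxy)-2-methylhex-5-en-2-yl]-4-(triisopropylsilyloxy)cyclohex-3-en-1-yl]ethan-1-one | CC(=O)[C@@H]1CC=C(O[Si](C(C)C)(C(C)C)C(C)C)C[C@@H]1C(C)(C)[C@H](O)[C@@H](OCOC)C=C | intermediate
10 | 1-[(1R,6S)-6-[(3S,4S)-3-(tert-butyldimethylsilyloxy)-4-(methoxymethoxy)-2-methylhex-5-en-2-yl]-4-(triisopropylsilyloxy)cyclohex-3-en-1-yl]ethan-1-one | CC(=O)[C@@H]1CC=C(O[Si](C(C)C)(C(C)C)C(C)C)C[C@@H]1C(C)(C)[C@H](O[Si](C)(C)C(C)(C)C)[C@@H](OCOC)C=C | intermediate
11 | tert-butyl{[(3S,4S)-4-(methoxymethoxy)-2-methyl-2-[(1S,6R)-6-(prop-1-en-2-yl)-3-(triisopropylsilyloxy)cyclohex-3-en-1-yl]hex-5-en-3-yl]oxy}dimethylsilane | C=C(C)[C@@H]1CC=C(O[Si](C(C)C)(C(C)C)C(C)C)C[C@@H]1C(C)(C)[C@H](O[Si](C)(C)C(C)(C)C)[C@@H](OCOC)C=C | intermediate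
12 | (5S,7S,8S,11R)-7-(tert-butyldimethylsilyloxy)-8-(methoxymethoxy)-6,6,10-trimethyl-3-(triisopropylsilyloxy)-cis-bicyclo[5.4.0]undeca-2,9-diene (longipinane locants) | CC1=C[C@H](OCOC)[C@@H](O[Si](C)(C)C(C)(C)C)C(C)(C)[C@H]2CC(O[Si](C(C)C)(C(C)C)C(C)C)=CC[C@@H]12 | intermediate
13 | (5S,7S,8S,11R)-7-(tert-butyldimethylsilyloxy)-8-(methoxymethoxy)-6,6,10-trimethyl-cis-bicyclo[5.4.0]undeca-1,9-dien-3-one (longipinane locants) | CC1=C[C@H](OCOC)[C@@H](O[Si](C)(C)C(C)(C)C)C(C)(C)[C@H]2CC(=O)C=C[C@@H]12 | intermediate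
14 | (5S,7S,8S,11R)-7-(tert-butyldimethylsilyloxy)-8-hydroxy-6,6,10-trimethyl-cis-bicyclo[5.4.0]undeca-1,9-dien-3-one (longipinane locants) | CC1=C[C@H](O)[C@@H](O[Si](C)(C)C(C)(C)C)C(C)(C)[C@H]2CC(=O)C=C[C@@H]12 | intermediate
15 | (5S,7S,8S,9R,10S,11R)-7-(tert-butyldimethylsilyloxy)-9,10-epoxy-8-hydroxy-6,6,10-trimethyl-cis-bicyclo[5.4.0]undec-1-en-3-one (longipinane locants) | C[C@@]12O[C@@H]1[C@H](O)[C@@H](O[Si](C)(C)C(C)(C)C)C(C)(C)[C@H]3CC(=O)C=C[C@@H]23 | intermediate
16 | (5S,7S,8S,9R,10S,11R)-7-(tert-butyldimethylsilyloxy)-9,10-epoxy-6,6,10-trimethyl-8-(triethylsilyloxy)-cis-bicyclo[5.4.0]undec-1-en-3-one (longipinane locants) | C[C@@]12O[C@@H]1[C@H](O[Si](CC)(CC)CC)[C@@H](O[Si](C)(C)C(C)(C)C)C(C)(C)[C@H]3CC(=O)C=C[C@@H]23 | intermediate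
17 | lithium C3–C4 enolate (cross-conjugated dienolate) of 16 | [Li+].C[C@@]12O[C@@H]1[C@H](O[Si](CC)(CC)CC)[C@@H](O[Si](C)(C)C(C)(C)C)C(C)(C)[C@H]3C=C([O-])C=C[C@@H]23 | intermediate
18 | (4S,5R,7S,8S,9S,10S,11R) tricyclic hydroxy enone: C3 ketone, C1=C2 alkene, cyclobutane C4–C5–C11–C10, 9-hydroxy, 8-(triethylsilyloxy), 7-(tert-butyldimethylsilyloxy), 6,6,10-trimethyl | CC[Si](CC)(CC)O[C@@H]1[C@@H](O[Si](C)(C)C(C)(C)C)C(C)(C)[C@@H]2[C@H]3C=CC(=O)[C@@H]2[C@@]3(C)[C@@H]1O | intermediate
19 | (3S,4S,5R,7S,8S,9S,10S,11R)-7-(tert-butyldimethylsilyloxy)-8-(triethylsilyloxy)longipin-1-ene-3,9-diol | CC[Si](CC)(CC)O[C@@H]1[C@@H](O[Si](C)(C)C(C)(C)C)C(C)(C)[C@@H]2[C@H]3C=C[C@](C)(O)[C@@H]2[C@@]3(C)[C@@H]1O | intermediate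
20 | (3S,4S,5R,7S,8S,9S,10S,11R)-7-(tert-butyldimethylsilyloxy)-3-hydroxy-8-(triethylsilyloxy)longipin-1-en-9-yl (R)-2-methylbutanoate | CC[Si](CC)(CC)O[C@@H]1[C@@H](O[Si](C)(C)C(C)(C)C)C(C)(C)[C@@H]2[C@H]3C=C[C@](C)(O)[C@@H]2[C@@]3(C)[C@@H]1OC(=O)[C@H](C)CC | intermediate
21 | (4R,5S,7S,8S,9S,10R,11R)-7-(tert-butyldimethylsilyloxy)-1-oxo-8-(triethylsilyloxy)longipin-2-en-9-yl (R)-2-methylbutanoate | CC[Si](CC)(CC)O[C@@H]1[C@@H](O[Si](C)(C)C(C)(C)C)C(C)(C)[C@@H]2[C@H]3C(=O)C=C(C)[C@@H]2[C@@]3(C)[C@@H]1OC(=O)[C@H](C)CC | intermediate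
22 | (4R,5S,7S,8S,9S,10R,11R)-7-(tert-butyldimethylsilyloxy)-8-hydroxy-1-oxolongipin-2-en-9-yl (R)-2-methylbutanoate | O[C@@H]1[C@@H](O[Si](C)(C)C(C)(C)C)C(C)(C)[C@@H]2[C@H]3C(=O)C=C(C)[C@@H]2[C@@]3(C)[C@@H]1OC(=O)[C@H](C)CC | intermediate
23 | (4R,5S,7S,8S,9S,10R,11R)-8-angeloyloxy-7-(tert-butyldimethylsilyloxy)-1-oxolongipin-2-en-9-yl (R)-2-methylbutanoate | C/C=C(/C)C(=O)O[C@@H]1[C@@H](O[Si](C)(C)C(C)(C)C)C(C)(C)[C@@H]2[C@H]3C(=O)C=C(C)[C@@H]2[C@@]3(C)[C@@H]1OC(=O)[C@H](C)CC | intermediate
24 | (4R,5S,7S,8R,9S,10R,11R)-8-angeloyloxy-7-hydroxy-1-oxolongipin-2-en-9-yl (R)-2-methylbutanoate | C/C=C(/C)C(=O)O[C@@H]1[C@@H](O)C(C)(C)[C@@H]2[C@H]3C(=O)C=C(C)[C@@H]2[C@@]3(C)[C@@H]1OC(=O)[C@H](C)CC | target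

**Totals and risks**

Total step count: 20. Longest linear sequence: 20 steps (1 or 3 to 24; all other building blocks enter as reagents).

Steps most likely to fail:

Step 14 (proposed new method). What may go wrong: proton transfer from the α′-enolate to the extended dienolate followed by vinylogous β-elimination that opens the epoxide, or no C–C bond formation at the fully substituted oxirane carbon. The fallback reverses the polarity and uses a classical internal enolate alkylation. It sets out from 16: the enolate formed with LiN(i-Pr)2 at −78 °C is hydroxylated with the Davis oxaziridine to the 4-hydroxy enone F1 (hydroxyl cis to H-5). MsCl/Et3N gives the 4-mesylate F2. BF3·OEt2 at −78 °C induces a Meinwald rearrangement of the epoxide with 1,2-hydride shift to the 9-keto mesylate F3. KOt-Bu in t-BuOH/THF then lets the C10 enolate of the 9-ketone displace the α-keto mesylate at C4 with inversion (4-exo-tet) to give the tricyclic 3,9-diketone F4. NaBH4 in MeOH at −40 °C should reduce the saturated 9-ketone, not the enone, from the face away from the 8-silyloxy group, and the route is rejoined at 18.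

Step 2. What may go wrong: slow turnover and weak facial discrimination, because the β-carbon of the enone is flanked by the quaternary centre. The fallback replaces the dienophile by an α-bromo enone, which binds the catalyst more firmly and reacts faster, and removes the halogen afterwards. It sets out from 3: Br2 then Et3N gives 2-bromo-4,4-dimethylcyclopent-2-en-1-one F5. Its Diels–Alder reaction with 2 under catalysis by the appropriate enantiomer of the step 2 oxazaborolidinium gives the ring-fusion bromide F6. Bu3SnH/AIBN (benzene, 80 °C) removes the bromine, with hydrogen delivered to the convex face, and the route is rejoined at the cis-hydrindanone 4.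

Step 17. What may go wrong: ionisation of the tertiary allylic chromate ester next to the strained four-membered ring (cyclobutylcarbinyl cation, ring opening or 1,2-shift) instead of the [3,3] shift. The fallback avoids the tertiary allylic alcohol and replaces steps 15–17. It sets out from 18: Steglich esterification with (R)-2-methylbutanoic acid gives the 9-ester enone F7. Conjugate reduction with LiBH(s-Bu)3 at −78 °C and trapping of the enolate with PhNTf2 gives the C2=C3 enol triflate F8. Me2CuLi replaces the triflate by methyl to give the 3-methyl-2-ene F9. Allylic oxidation of the C1 methylene with CrO3·3,5-dimethylpyrazole then gives the enone, and the route is rejoined at 21.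

**Further compounds**

F1 | step 14 | 4-hydroxy derivative of 16 (hydroxyl cis to H-5) | C[C@@]12O[C@@H]1[C@H](O[Si](CC)(CC)CC)[C@@H](O[Si](C)(C)C(C)(C)C)C(C)(C)[C@H]3[C@H](O)C(=O)C=C[C@@H]23
F2 | step 14 | 4-methanesulfonate of F1 | C[C@@]12O[C@@H]1[C@H](O[Si](CC)(CC)CC)[C@@H](O[Si](C)(C)C(C)(C)C)C(C)(C)[C@H]3[C@H](OS(C)(=O)=O)C(=O)C=C[C@@H]23
F3 | step 14 | bicyclic 9-keto 4-mesylate (10-H, C3 enone) | C[C@@H]1C(=O)[C@H](O[Si](CC)(CC)CC)[C@@H](O[Si](C)(C)C(C)(C)C)C(C)(C)[C@H]2[C@H](OS(C)(=O)=O)C(=O)C=C[C@@H]12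
F4 | step 14 | tricyclic 3,9-diketone (9-oxo analogue of 18) | CC[Si](CC)(CC)O[C@@H]1[C@@H](O[Si](C)(C)C(C)(C)C)C(C)(C)[C@@H]2[C@H]3C=CC(=O)[C@@H]2[C@@]3(C)C1=O
F5 | step 2 | 2-bromo-4,4-dimethylcyclopent-2-en-1-one | CC1(C)CC(=O)C(Br)=C1
F6 | step 2 | (3aR,7aS)-7a-bromo-3,3-dimethyl-5-(triisopropylsilyloxy)-2,3,3a,4,7,7a-hexahydro-1H-inden-1-one | O=C1CC(C)(C)[C@H]2CC(O[Si](C(C)C)(C(C)C)C(C)C)=CC[C@@]12Br
F7 | step 17 | 9-O-[(R)-2-methylbutanoyl] ester of 18 | CC[Si](CC)(CC)O[C@@H]1[C@@H](O[Si](C)(C)C(C)(C)C)C(C)(C)[C@@H]2[C@H]3C=CC(=O)[C@@H]2[C@@]3(C)[C@@H]1OC(=O)[C@H](C)CC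
F8 | step 17 | C2=C3 enol triflate from F7 | CC[Si](CC)(CC)O[C@@H]1[C@@H](O[Si](C)(C)C(C)(C)C)C(C)(C)[C@@H]2[C@H]3CC=C(OS(=O)(=O)C(F)(F)F)[C@@H]2[C@@]3(C)[C@@H]1OC(=O)[C@H](C)CC
F9 | step 17 | 3-methyl-2-ene (1-deoxo analogue of 21) | CC[Si](CC)(CC)O[C@@H]1[C@@H](O[Si](C)(C)C(C)(C)C)C(C)(C)[C@@H]2[C@H]3CC=C(C)[C@@H]2[C@@]3(C)[C@@H]1OC(=O)[C@H](C)CC
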